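Ring B is disconnected at C1–C8a. C1 carries a cation-stabilising 4-oxygenated aryl group and C3 an aroyl group. Joining C1 and C3 turns this 1,3-donor–acceptor pair into a donor–acceptor cyclopropane, with catechol ring A attached to C3 through a C4 ketone. The precursor is therefore a cyclopropane made of C1, C2 and C3: 4-methoxyphenyl on C1, one 2,4-dimethoxybenzoyl group on C2 and, on quaternary C3, a second 2,4-dimethoxybenzoyl plus the 3,4-dimethoxybenzoyl group. In one operation SnCl4 opens C1–C3 and ring A closes on C1, forming ring B as a 4-tetralone with C1 trans to C2. The C4 oxygen then leaves through the enol triflate.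

Key step: step 4

Remarks on the chemistry:
- Numbering: ring B keeps the numbering of the target (C1 = CH–aryl, C2 = CH–aroyl, C3, C4, C4a, C8a) from the tetralone onwards. The cyclopropane is numbered C1 (quaternary), C2 (CH–aroyl), C3 (CH–aryl).
- Assumption: the quinine-derived thiourea of step 2 is taken to give the 3S adduct. If the sense is the reverse, its quinidine-derived pseudoenantiomer is used.
- Stereochemical relay: only the aroyl-bearing CH of the cyclopropane carries stereochemical information through the key step. The aryl-bearing carbon is ionised and the quaternary carbon becomes trigonal, so the cyclopropane is used as both epimers at its quaternary carbon.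
- Polarity of the cyclopropane closure: the ring is closed by a ketone enolate attacking the halogenated diketone carbon. The reverse polarity (a 1,3-diketone enolate closing on an α-onium or α-halo ketone, as in ylide additions to the arylidene diketone) is avoided because it closes through oxygen to 2,3-dihydrofurans.
- The chalcone of step 2 is the commercial drug substance metochalcone.

Step 1
Reactants: 1 3',4'-dimethoxyacetophenone; 2 methyl 2,4-dimethoxybenzoate
Product: 3 1-(2,4-dimethoxyphenyl)-3-(3,4-dimethoxyphenyl)propane-1,3-dione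
Conditions: NaH (2.2 equiv), THF, reflux; aq. HCl
Reagents that add atoms: none
Why: Crossed Claisen condensation in which the acetophenone enolate is acylated by the non-enolisable benzoate and the equilibrium is pulled over by deprotonation of the 1,3-diketone formed.

Step 2
Reactants: 3 1-(2,4-dimethoxyphenyl)-3-(3,4-dimethoxyphenyl)propane-1,3-dione; 4 (E)-1-(2,4-dimethoxyphenyl)-3-(4-methoxyphenyl)prop-2-en-1-one
Product: 5 (3S)-2-(3,4-dimethoxybenzoyl)-1,5-bis(2,4-dimethoxyphenyl)-3-(4-methoxyphenyl)pentane-1,5-dione (both epimers at C2)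
Conditions: N-[3,5-bis(trifluoromethyl)phenyl]-N'-[(8α,9S)-6'-methoxycinchonan-9-yl]thiourea (10 mol %), toluene (1 M), 40 °C
Reagents that add atoms: none
Why: Bifunctional amine–thiourea-catalysed Michael addition of a 1,3-diketone to a chalcone, in which the quinuclidine deprotonates the diketone and the thiourea holds the enone so that the carbon nucleophile reaches one face of the β-carbon and sets C3 as S, while the labile diketone CH (C2) needs no control.

Step 3
Reactants: 5 (3S)-2-(3,4-dimethoxybenzoyl)-1,5-bis(2,4-dimethoxyphenyl)-3-(4-methoxyphenyl)pentane-1,5-dione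
Product: 7 (2S,3R)-1-(3,4-dimethoxybenzoyl)-1,2-bis(2,4-dimethoxybenzoyl)-3-(4-methoxyphenyl)cyclopropane (2,3-trans; both epimers at C1), via tertiary iodide 6 (not isolated)
Conditions: I2 (1.1 equiv), then DBU (2.2 equiv) added slowly, CH2Cl2, 0 °C
Reagents that add atoms: none
Why: Iodine-mediated oxidative cyclopropanation of a 1,3-dicarbonyl–enone Michael adduct (iodination of the diketone carbon, then 3-exo-tet alkylation by the ketone enolate that DBU generates at C4 of the pentanedione), a polarity in which the closing nucleophile is a simple ketone enolate attacking carbon and not a diketone enolate free to close through oxygen; the aroyl group ends up trans to the 4-methoxyphenyl group, so the centre set in step 2 fixes the new C2 centre as S, and both epimers at the quaternary carbon are carried on.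

Step 4
Reactants: 7 (2S,3R)-1-(3,4-dimethoxybenzoyl)-1,2-bis(2,4-dimethoxybenzoyl)-3-(4-methoxyphenyl)cyclopropane
Product: 8 (1R,2S)-2,3-bis(2,4-dimethoxybenzoyl)-6,7-dimethoxy-1-(4-methoxyphenyl)-1,2-dihydronaphthalen-4-ol (endocyclic enol of the 4-tetralone)
Conditions: SnCl4 (2.5 equiv), CH2Cl2 (0.01 M), −78 to −20 °C; aq. HCl
Reagents that add atoms: none
Why: SnCl4 chelates the geminal diketone and heterolyses the strained C1–C3 bond (ring B numbering), which is polarised between the 4-methoxyphenyl donor and two acyl acceptors, giving a quinoid benzylic cation at C1 and a tin diketonate; a concerted displacement is impossible because ring A is tethered to the leaving carbon, so full ionisation precedes closure. Ring A, held cis to C2 on the chelated diketonate, attacks C1 through C8a (para to the C6 methoxy group) in a Friedel–Crafts closure of ring B that is 6-exo-trig with respect to the quinoid cation, and loss of the arene proton delivers the tetralone as its tin enolate. The closest known reaction is the Lewis-acid cyclisation of aryl 2-arylcyclopropyl ketones to 4-aryl-1-tetralones (formal homo-Nazarov). C1 is rebuilt from a planar cation under control of C2: with C2–H eclipsing the cation plane to relieve allylic strain, the tethered ring A can add only to the face anti to the C2 aroyl group, which gives the 1,2-trans (1R,2S) product that is also the more stable epimer. The step needs carbon instead of oxygen capture of the cation, the correct arene and retention at C2: tin occupies both diketonate oxygens, the geminal 2,4-dimethoxybenzoyl ring has only an unactivated ortho CH (its ipso attack is reversible), and low temperature with high dilution should let closure outrun loss of C2–H and intermolecular arylation.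

Step 5
Reactants: 8 (1R,2S)-2,3-bis(2,4-dimethoxybenzoyl)-6,7-dimethoxy-1-(4-methoxyphenyl)-1,2-dihydronaphthalen-4-ol
Product: 9 (1R,2S)-2,3-bis(2,4-dimethoxybenzoyl)-6,7-dimethoxy-1-(4-methoxyphenyl)-1,2-dihydronaphthalen-4-yl trifluoromethanesulfonate
Conditions: KN(SiMe3)2 (1.05 equiv), PhNTf2 (1.2 equiv), THF, −78 to 0 °C; cold dilute aq. HCl
Reagents that add atoms: N-phenylbis(trifluoromethanesulfonimide), O=S(=O)(N(c1ccccc1)S(=O)(=O)C(F)(F)F)C(F)(F)F
Why: O-Sulfonylation of the potassium diketonate (enol triflate formation), expected at the ring oxygen on C4 because the resulting C3=C4 bond stays conjugated with ring A and the exocyclic oxygen is screened by its ortho-methoxyaryl group and the C2 aroyl group, as in the endocyclic triflation known for 2-acylcycloalkanones, while one equivalent of base leaves C2–H untouched.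

Step 6
Reactants: 9 (1R,2S)-2,3-bis(2,4-dimethoxybenzoyl)-6,7-dimethoxy-1-(4-methoxyphenyl)-1,2-dihydronaphthalen-4-yl trifluoromethanesulfonate
Product: 10 (1R,2S)-2,3-bis(2,4-dimethoxybenzoyl)-6,7-dimethoxy-1-(4-methoxyphenyl)-1,2-dihydronaphthalene
Conditions: Pd(OAc)2 (5 mol %), PPh3 (10 mol %), HCO2H, Et3N, DMF, 60 °C
Reagents that add atoms: none
Why: Palladium-catalysed formate reduction of a vinyl triflate, in which zerovalent palladium inserts into the C4–O bond that the β-carbonyl activates, formate replaces triflate and loses CO2, and reductive elimination places hydrogen on C4 without touching the enone, the aryl ethers or the two stereocentres.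

Step 7
Reactants: 10 (1R,2S)-2,3-bis(2,4-dimethoxybenzoyl)-6,7-dimethoxy-1-(4-methoxyphenyl)-1,2-dihydronaphthalene
Product: 11 (1R,2S)-2,3-bis(2,4-dihydroxybenzoyl)-1-(4-hydroxyphenyl)-1,2-dihydronaphthalene-6,7-diol (CNP0195549.2)
Conditions: BBr3 (14 equiv), CH2Cl2, −78 °C to rt; MeOH, H2O
Reagents that add atoms: none
Why: Lewis-acid cleavage of aryl methyl ethers, in which BBr3 coordinates each ether oxygen and bromide removes the methyl group as MeBr, the ortho-methoxy ketones reacting first through chelation and the other five ethers with excess reagent at room temperature, while C1 cannot epimerise and C2 already holds the more stable trans arrangement.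

Compound list
1 | 3',4'-dimethoxyacetophenone | CC(=O)c1ccc(OC)c(OC)c1 | starting material
2 | methyl 2,4-dimethoxybenzoate | COC(=O)c1ccc(OC)cc1OC | starting material
3 | 1-(2,4-dimethoxyphenyl)-3-(3,4-dimethoxyphenyl)propane-1,3-dione | O=C(CC(=O)c1ccc(OC)c(OC)c1)c1ccc(OC)cc1OC | intermediate
4 | (E)-1-(2,4-dimethoxyphenyl)-3-(4-methoxyphenyl)prop-2-en-1-one (metochalcone) | COc1ccc(/C=C/C(=O)c2ccc(OC)cc2OC)cc1 | starting material
5 | (3S)-2-(3,4-dimethoxybenzoyl)-1,5-bis(2,4-dimethoxyphenyl)-3-(4-methoxyphenyl)pentane-1,5-dione, both epimers at C2 | O=C(c1ccc(OC)cc1OC)C[C@H](c1ccc(OC)cc1)C(C(=O)c1ccc(OC)cc1OC)C(=O)c1ccc(OC)c(OC)c1 | intermediate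
6 | (3R)-2-(3,4-dimethoxybenzoyl)-1,5-bis(2,4-dimethoxyphenyl)-2-iodo-3-(4-methoxyphenyl)pentane-1,5-dione (same spatial arrangement at C3 as in 5; both epimers at C2) | O=C(c1ccc(OC)cc1OC)C[C@H](c1ccc(OC)cc1)C(I)(C(=O)c1ccc(OC)cc1OC)C(=O)c1ccc(OC)c(OC)c1 | intermediate (not isolated)
7 | (2S,3R)-1-(3,4-dimethoxybenzoyl)-1,2-bis(2,4-dimethoxybenzoyl)-3-(4-methoxyphenyl)cyclopropane, 2,3-trans, both epimers at C1 | O=C(c1ccc(OC)cc1OC)[C@H]1[C@H](c2ccc(OC)cc2)C1(C(=O)c1ccc(OC)cc1OC)C(=O)c1ccc(OC)c(OC)c1 | intermediate
8 | (1R,2S)-2,3-bis(2,4-dimethoxybenzoyl)-6,7-dimethoxy-1-(4-methoxyphenyl)-1,2-dihydronaphthalen-4-ol, enol form of the 4-tetralone | O=C(C1=C(O)c2cc(OC)c(OC)cc2[C@@H](c2ccc(OC)cc2)[C@@H]1C(=O)c1ccc(OC)cc1OC)c1ccc(OC)cc1OC | intermediate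
9 | (1R,2S)-2,3-bis(2,4-dimethoxybenzoyl)-6,7-dimethoxy-1-(4-methoxyphenyl)-1,2-dihydronaphthalen-4-yl trifluoromethanesulfonate | O=C(C1=C(OS(=O)(=O)C(F)(F)F)c2cc(OC)c(OC)cc2[C@@H](c2ccc(OC)cc2)[C@@H]1C(=O)c1ccc(OC)cc1OC)c1ccc(OC)cc1OC | intermediate
10 | (1R,2S)-2,3-bis(2,4-dimethoxybenzoyl)-6,7-dimethoxy-1-(4-methoxyphenyl)-1,2-dihydronaphthalene | O=C(C1=Cc2cc(OC)c(OC)cc2[C@@H](c2ccc(OC)cc2)[C@@H]1C(=O)c1ccc(OC)cc1OC)c1ccc(OC)cc1OC | intermediate
11 | (1R,2S)-2,3-bis(2,4-dihydroxybenzoyl)-1-(4-hydroxyphenyl)-1,2-dihydronaphthalene-6,7-diol (CNP0195549.2) | O=C(C1=Cc2cc(O)c(O)cc2[C@@H](c2ccc(O)cc2)[C@@H]1C(=O)c1ccc(O)cc1O)c1ccc(O)cc1O | target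

Total step count: 7
Longest linear sequence: 7 steps (1 to 11; chalcone 4 enters in step 2)

Steps most likely to fail

Step 4 (key step). The open benzylic cation may shed the C2 proton, or be held up by reversible oxygen capture, before ring A closes. Re-protonation would then feed material that is scrambled at C2 into the closure, and the enantiomeric purity of 8 would fall. The fallback sets out from 7 and comes back at 8, and it moves the stereocontrol from the substrate to a catalyst. Cyclopropane 7 is opened on purpose with DBU in MeCN at 50 °C (E1cB opening through the C2 enolate) to 2-(3,4-dimethoxybenzoyl)-3-(2,4-dimethoxybenzoyl)-1-(2,4-dimethoxyphenyl)-4-(4-methoxyphenyl)but-3-en-1-one F1, in which the former C2 is trigonal. A chiral Brønsted acid, (R)-3,3'-bis(2,4,6-triisopropylphenyl)-1,1'-binaphthyl-2,2'-diyl N-triflylphosphoramide (or its enantiomer, whichever gives 1R), then protonates the enone carbonyl of F1. As the counter-anion of the resulting C1 cation it should direct the intramolecular conjugate Friedel–Crafts closure of ring A on C1. C2 is set afterwards by protonation to the more stable trans arrangement, which gives 8.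

Step 3. Iodine may migrate to the ketone α-carbon, after which the diketone enolate closes through oxygen to a 2,3-dihydrofuran. Retro-Michael cleavage of 5 under DBU may erode the enantiomeric purity, and excess base may open 7. The fallback sets out from 3 (with chalcone 4) and comes back at 7, passing by 5 and 6, so it also covers a sluggish Michael addition in step 2. Diketone 3 is brominated with NBS to 2-bromo-1-(2,4-dimethoxyphenyl)-3-(3,4-dimethoxyphenyl)propane-1,3-dione F2. F2 is then added to 4 under solid K2CO3 in mesitylene at 0 °C with N-[3,5-bis(trifluoromethyl)benzyl]quinidinium bromide or its quininium pseudoenantiomer, whichever gives the 2S,3R ring. This is a phase-transfer Michael-initiated ring closure of the kind known for bromomalonates and chalcones. The C2 ketone enolate born in the conjugate addition closes at once on the C–Br carbon, so no free diketone enolate and no separate halogenation of an adduct are involved.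

Step 5. Sulfonylation may occur at the exocyclic enolate oxygen; reduction would then leave the alkene outside ring B. The fallback sets out from 8 and comes back at 10, passing by 9, and it uses that same exocyclic preference. Methylation on oxygen (Me2SO4, K2CO3, acetone) gives (1R,2S)-2-(2,4-dimethoxybenzoyl)-3-[(2,4-dimethoxyphenyl)(methoxy)methylidene]-6,7-dimethoxy-1-(4-methoxyphenyl)-2,3-dihydronaphthalen-4(1H)-one F3. Reduction with i-Bu2AlH (CH2Cl2, −78 °C) of the C4 carbonyl and of the C2 aroyl carbonyl gives the diol F4. Mild acid (PPTS, wet acetone) hydrolyses the enol ether with loss of the C4 hydroxyl (Stork–Danheiser transposition) and gives the C3-aroyl C3=C4 enone carrying a C2 carbinol, hydroxy enone F5. Dess–Martin periodinane re-oxidises that carbinol and gives 10.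

Further compounds
F1 | step 4 | 2-(3,4-dimethoxybenzoyl)-3-(2,4-dimethoxybenzoyl)-1-(2,4-dimethoxyphenyl)-4-(4-methoxyphenyl)but-3-en-1-one (alkene geometry and C2 undefined) | COc1ccc(C=C(C(=O)c2ccc(OC)cc2OC)C(C(=O)c2ccc(OC)cc2OC)C(=O)c2ccc(OC)c(OC)c2)cc1
F2 | step 3 | 2-bromo-1-(2,4-dimethoxyphenyl)-3-(3,4-dimethoxyphenyl)propane-1,3-dione | O=C(C(Br)C(=O)c1ccc(OC)c(OC)c1)c1ccc(OC)cc1OC
F3 | step 5 | (1R,2S)-2-(2,4-dimethoxybenzoyl)-3-[(2,4-dimethoxyphenyl)(methoxy)methylidene]-6,7-dimethoxy-1-(4-methoxyphenyl)-2,3-dihydronaphthalen-4(1H)-one (alkene geometry undefined) | COC(=C1C(=O)c2cc(OC)c(OC)cc2[C@@H](c2ccc(OC)cc2)[C@@H]1C(=O)c1ccc(OC)cc1OC)c1ccc(OC)cc1OC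
F4 | step 5 | (1R,2S)-3-[(2,4-dimethoxyphenyl)(methoxy)methylidene]-2-[(2,4-dimethoxyphenyl)(hydroxy)methyl]-6,7-dimethoxy-1-(4-methoxyphenyl)-1,2,3,4-tetrahydronaphthalen-4-ol (carbinol centres and alkene geometry undefined) | COC(=C1C(O)c2cc(OC)c(OC)cc2[C@@H](c2ccc(OC)cc2)[C@@H]1C(O)c1ccc(OC)cc1OC)c1ccc(OC)cc1OC
F5 | step 5 | (1R,2S)-3-(2,4-dimethoxybenzoyl)-2-[(2,4-dimethoxyphenyl)(hydroxy)methyl]-6,7-dimethoxy-1-(4-methoxyphenyl)-1,2-dihydronaphthalene (carbinol centre undefined) | O=C(C1=Cc2cc(OC)c(OC)cc2[C@@H](c2ccc(OC)cc2)[C@@H]1C(O)c1ccc(OC)cc1OC)c1ccc(OC)cc1OC
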